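# Proposed synthesis of (2S,3S,4S,5R)-2,5-bis(4-hydroxy-3,5-dimethoxyphenyl)-3,4-dimethyloxolane (CNP0217414.2)

## Structural features

The target is a single oxolane ring (O1, C2–C5) with a 4-hydroxy-3,5-dimethoxyphenyl group on C2 and on C5 and a methyl group on C3 and on C4. The four stereocentres are contiguous and read from the SMILES as (2S,3S,4S,5R). The C2 aryl is trans to the C3 methyl, the two methyls are trans, and the C5 aryl is cis to the C4 methyl, so the two aryl groups are cis across the ring oxygen. Because the aryl groups are identical, the two halves differ only in that one aryl/methyl pair is trans and the other cis, and a synthesis has to tell the two benzylic positions apart. Both ring C–O bonds are benzylic and para to a free phenol. Acid, hot base or hydrogenolysis can therefore open or epimerise them through a benzylic cation or quinone methide, and the electron-rich phenols are easily over-oxidised. The real difficulty is twofold: the 4,5-cis aryl/methyl pair is the less stable arrangement and must be fixed by a reagent and then kept from equilibrating, and the trans (dl-type) methyl pair is the one that substrate-controlled additions to an alkene next to C4 tend not to give. The key step uses the C2 aryl: as a free 4-hydroxy-3,5-dimethoxyphenyl group it can be oxidised by two electrons to a para-quinone methide whose exocyclic carbon is C2, five atoms from the oxygen on C5, so that this hydroxyl can form O1–C2.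

## Logic of the disconnections

Remark on the structures: the configurations written for 14 and 16 agree with 17 at every shared centre ((1R,2S,3R) in 14 corresponds to C5 R, C4 S, C3 S of the ring), so both are used as drawn. What needs attention is how C3 is set (fourth paragraph).

**17 ⇒ 16.** The O–CH2Ph bond on the C5 aryl is cut. This group exists only to make the two phenols different, so that the oxidation in step 7 touches one ring and not the other. The gain is the end-differentiation of an almost symmetric molecule. The demand is that hydrogenolysis take the aryl benzyl ether and leave the two benzylic C–O bonds of the ring.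

**16 ⇒ 14 (through 15).** The O1–C2 bond is cut, which opens the ring and removes the C2 stereocentre. C2 is the right place because it is the one centre whose configuration (aryl trans to the C3 methyl) is the one the substrate itself prefers. The free phenol on that ring also allows C2 to be made electrophilic without a leaving group. The gain is an acyclic 1,4-diarylbutanol with three stereocentres. The demand is a chemoselective two-electron oxidation of one phenol, a ring closure that outruns the other reactions of 15, and a precursor in which C5, C4 and C3 are already correct, since nothing later can mend them.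

**14 ⇒ 10 + 12 (through 13).** The bond between the benzylic CH2 (C4 of the butanol, C2 of the ring) and its aryl ring is cut as an sp3–sp2 cross-coupling. This separates an aryl bromide made in one step from a four-carbon chain that carries all three stereocentres. The demand is that a primary, β-branched alkylboron transmetalate next to a free secondary benzylic alcohol. The phenol must also be masked during coupling and freed afterwards without loss of the benzyl ether, which a silyl ether cleaved by fluoride in the same flask allows.

**10 ⇒ 8 (through 9).** The C4–B and C3–H bonds are cut (retro-hydroboration of a 1,1-disubstituted alkene), turning the C3 stereocentre into a prochiral alkene carbon. The demand is delivery of hydrogen to the face of C3 that makes the two methyls syn in the extended chain (trans on the ring). A hindered dialkylborane such as 9-BBN cannot be relied on for this. Next to a methyl-bearing allylic centre it is expected to attack anti to the large C1 substituent with the allylic hydrogen eclipsing the alkene, which leads mainly to the C3 epimer (methyls anti, cis on the ring), and C3 cannot be corrected later. The design therefore puts this centre under catalyst control (chiral copper hydride with pinacolborane). The O–B bond of 8 is left in place as the protecting group of the carbinol during this step: a free hydroxyl would only be borylated again by the hydroborating reagent, with loss of hydrogen and of one more equivalent of reagent. The cost is an isolated boronic ester in place of a borane made and used in one flask.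

**8 ⇒ 3 + 7.** The C1–C2 bond between the carbinol carbon and the methyl-bearing carbon is cut (allylboration). One closed six-membered transition state sets both the carbinol centre and its neighbour, which is the 4,5-cis pair of the ring, and leaves the alkene needed for the next step. The demand is a Z-configured allylboron reagent (syn product), face selection at the aldehyde by a chiral acid, an aldehyde without a free phenol, and a non-aqueous isolation that keeps the borate.

**7 ⇒ 4 + 5 (through 6).** The bond between the alkene carbon and the boron-bearing CH2 is cut. The Z geometry is bought in 4 and carried through with retention, which avoids any regio- or stereochemical question in making the allylboron reagent. The demand is lithium–bromine exchange at low temperature, then attack at boron and 1,2-shift with loss of chloride.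

**3 ⇒ 1 + 2 and 12 ⇒ 11.** The O–CH2Ph and O–Si bonds of two different protecting groups are cut. Benzyl survives fluoride and silyl is removed by fluoride beside benzyl, which is all the orthogonality the route needs. The demand is clean O-functionalisation of two hindered 2,6-dimethoxyphenols.

## Other disconnections considered

**Alternative 1:** The two C–CH3 bonds at C3 and C4 are cut.
- **Forward step:** Me2CuLi adds to the β-carbon (C3) of the enantioenriched γ-aryl butenolide A2 from the face opposite the aryl group. The enolate is then methylated at C4 by MeI from the face opposite the new methyl, giving the all-trans lactone A1 in one flask. Aryl addition to the lactone carbonyl, ionic reduction at C5 and cleavage of both benzyl ethers of A3 would finish the route.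
- **In favour:** both methyl centres come from one resident centre by cyclic substrate control. On the trans methyl pair this plan is the better one, since the chosen plan must impose that relationship with a chiral catalyst against the bias of its substrate. It is also the better on protecting groups (two identical benzyl ethers, no need to tell the phenols apart) and about equal in step count.
- **Against:** the only stereocentre of A2 carries a hydrogen that is benzylic, allylic and α to oxygen, and the basic cuprate medium can racemise it through the 2-oxyfuran. Enolates formed by cuprate addition are slow to alkylate, so the one-flask double methylation may need to be split. The 4,5-cis pair would come last, from hydride delivery at C5 under a Lewis acid that can also ionise the electron-rich benzylic C–O bonds and let the ring drift to the all-trans isomer.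
- **Comparison:** the chosen plan fixes the cis pair first, by a reagent, and closes the ring in a near-neutral medium. The mechanisms are polar substrate-controlled additions here against reagent-controlled boron chemistry and an oxidative closure there.

**Alternative 2:** The C3–C4 and O1–C2 bonds are cut, a formal [3+2] across a propenyl C=C.
- **Forward step:** Enantiopure Rh2(PTTL)4 (dirhodium tetrakis[N-phthaloyl-tert-leucinate], divalent rhodium), of the sense that gives (2S,3S)-A4, decomposes the aroyl diazo ester A5. The carbenoid carbon bonds to the methyl-bearing carbon of the (E)-propenylarene A6 and the ketone oxygen to the benzylic carbon, giving the trans dihydrofuran A4.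
- **In favour:** it is the most convergent plan. The ring, two bonds and the C2/C3 pair with absolute control arise in one catalytic step from two simple halves. On convergence it is the better plan, and on setting C2 trans to C3 it is the equal of the chosen plan.
- **Against:** A4 is both over-functionalised and under-reduced. The ester at C4 must be cut down to a methyl group (reduction, activation, reduction). The tetrasubstituted enol ether C4=C5 must then be reduced to create two further centres (3,4-trans and 4,5-cis) under acidic ionic conditions that threaten the benzylic ethers and offer no clear control of the cis pair. Acceptor-substituted carbenoids may also give cyclopropanes with styrene-type alkenes.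
- **Comparison:** about five steps follow the key step against one in the chosen plan, and control at C4 and C5 is weaker, while the chosen plan has all three precursor centres in place before the ring exists.

**Alternative 3:** The C2–aryl and O1–C2 bonds are cut at the terminal alkene carbon of alkenol A8, the free alcohol of borate ester 8.
- **Forward step:** Pd(OAc)2 (divalent palladium) with benzoquinone as oxidant transfers the aryl group of boronic acid A7 to the CH2 terminus of A8. β-Hydride elimination and re-insertion move palladium to the benzylic carbon, and C–O bond formation with the hydroxyl closes the ring to A3, from which both benzyl ethers are then removed.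
- **In favour:** step economy, on which it is clearly the better plan. It shares steps 1 to 3 with the chosen route (step 3 ending with an aqueous work-up that gives A8 in place of 8), replaces steps 4 to 7 by one, and needs no differentiation of the phenols.
- **Against:** the alkene of A8 is 1,1-disubstituted, so insertion gives a tertiary alkylpalladium with three kinds of β-hydrogen. Elimination toward C4 would destroy that stereocentre and elimination toward the methyl gives an exo-methylene isomer. C3 would be created by palladium hydride re-insertion and C2 by the C–O bond formation, neither with a controlling element that can be named in advance.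
- **Comparison:** on structure and mechanism the chosen plan is stronger, since it sets C3 by a chiral catalyst and C2 by allylic strain in a defined intermediate. On the number of steps the alternative wins.

Key step: step 7

Assumption: (Z)-2-bromobut-2-ene is bought as the single isomer. The antipodes written for the two chiral catalysts are those expected by analogy with simpler aryl aldehydes and 2-methyl-1-alkenes, and the other antipode is used if the first run shows the opposite sense.

## Route

Step 1
Reactants: 1 syringaldehyde (4-hydroxy-3,5-dimethoxybenzaldehyde); 2 benzyl bromide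
Product: 3 4-(benzyloxy)-3,5-dimethoxybenzaldehyde
Conditions: K2CO3, DMF, 60 °C
Reagents that add atoms: none
Why: Williamson ether synthesis on the acidic para-formyl phenoxide; the benzyl ether keeps this phenol from being oxidised in step 7 and is inert to every step before step 8.

Step 2
Reactants: 4 (Z)-2-bromobut-2-ene; 5 2-(chloromethyl)-4,4,5,5-tetramethyl-1,3,2-dioxaborolane
Product: 7 4,4,5,5-tetramethyl-2-[(2Z)-2-methylbut-2-en-1-yl]-1,3,2-dioxaborolane, via (E)-but-2-en-2-yllithium 6 (not isolated)
Conditions: t-BuLi (2.0 equiv), THF, −78 °C; then 5, −78 °C to rt
Reagents that add atoms: none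
Why: Lithium–bromine exchange on an alkenyl bromide keeps the alkene geometry at −78 °C, and the alkenyllithium adds to boron of 5 to give an ate complex that undergoes 1,2-migration with loss of chloride (Matteson-type homologation). The CH2B group therefore ends up cis to the terminal methyl, the Z geometry that step 3 turns into the syn pair.

Step 3
Reactants: 3 4-(benzyloxy)-3,5-dimethoxybenzaldehyde; 7 4,4,5,5-tetramethyl-2-[(2Z)-2-methylbut-2-en-1-yl]-1,3,2-dioxaborolane
Product: 8 2-{[(1R,2S)-1-[4-(benzyloxy)-3,5-dimethoxyphenyl]-2,3-dimethylbut-3-en-1-yl]oxy}-4,4,5,5-tetramethyl-1,3,2-dioxaborolane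
Conditions: (R)-TRIP [(R)-3,3'-bis(2,4,6-triisopropylphenyl)-1,1'-binaphthalene-2,2'-diyl hydrogen phosphate] (5 mol %), 4 Å MS, toluene, −30 °C; filtered under Ar and concentrated, no aqueous work-up
Reagents that add atoms: none
Why: Chiral-phosphoric-acid-catalysed allylboration through a closed chair (Zimmerman–Traxler) transition state, in which the Z γ-methyl is axial and gives the syn relationship of oxygen and methyl. The (R)-acid, hydrogen-bonded to a boronate oxygen and the formyl hydrogen, is the antipode that directs attack to the Re face of aryl aldehydes, so C1 should be R and C2 S. The addition product is the borate ester itself, and it is kept as such because pinacolborane in step 4 would only borylate a free hydroxyl again.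

Step 4
Reactants: 8 2-{[(1R,2S)-1-[4-(benzyloxy)-3,5-dimethoxyphenyl]-2,3-dimethylbut-3-en-1-yl]oxy}-4,4,5,5-tetramethyl-1,3,2-dioxaborolane
Product: 10 (1R,2S,3R)-1-[4-(benzyloxy)-3,5-dimethoxyphenyl]-2,3-dimethyl-4-(4,4,5,5-tetramethyl-1,3,2-dioxaborolan-2-yl)butan-1-ol, via O,C-diboryl intermediate 9 (not isolated)
Conditions: CuCl (5 mol %), (R)-DTBM-SEGPHOS [(R)-5,5'-bis{bis(3,5-di-tert-butyl-4-methoxyphenyl)phosphino}-4,4'-bi-1,3-benzodioxole] (5.5 mol %), KOtBu (15 mol %), HBpin (1.5 equiv), toluene, rt; then aq. NH4Cl
Reagents that add atoms: pinacolborane, CC1(C)OBOC1(C)C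
Why: Copper hydride-catalysed enantioselective anti-Markovnikov hydroboration of a 1,1-disubstituted alkene (monovalent copper with a bulky bisphosphine): L*Cu–H adds with copper on the CH2 terminus and hydrogen on C3, σ-bond metathesis with pinacolborane releases the primary boronate 9 and regenerates the hydride, and aqueous ammonium chloride then hydrolyses only the O–B bond. The ligand antipode is the one that delivers hydrogen to the Si face of C3 (3R, methyls syn), so C3 is set by the catalyst and not by the substrate bias that would make 9-BBN give mainly the C3 epimer. The alkoxide charge beyond that needed to form the copper alkoxide takes up the phosphoric acid carried over from step 3.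

Step 5
Reactants: 11 4-bromo-2,6-dimethoxyphenol
Product: 12 (4-bromo-2,6-dimethoxyphenoxy)(tert-butyl)dimethylsilane
Conditions: TBSCl, imidazole, DMF, rt
Reagents that add atoms: tert-butyl(chloro)dimethylsilane, CC(C)(C)[Si](C)(C)Cl
Why: Imidazole-promoted O-silylation of the phenol; the silyl ether keeps the bromide from entering the coupling as an electron-rich phenoxide and is the one group that fluoride removes beside the benzyl ether.

Step 6
Reactants: 10 (1R,2S,3R)-1-[4-(benzyloxy)-3,5-dimethoxyphenyl]-2,3-dimethyl-4-(4,4,5,5-tetramethyl-1,3,2-dioxaborolan-2-yl)butan-1-ol; 12 (4-bromo-2,6-dimethoxyphenoxy)(tert-butyl)dimethylsilane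
Product: 14 (1R,2S,3R)-1-[4-(benzyloxy)-3,5-dimethoxyphenyl]-4-(4-hydroxy-3,5-dimethoxyphenyl)-2,3-dimethylbutan-1-ol, via silyl ether 13 (not isolated)
Conditions: Pd(OAc)2 (5 mol %), RuPhos (10 mol %), K3PO4 (3 equiv), toluene/H2O (10:1), 90 °C; then Bu4NF (1.2 equiv), THF, 0 °C
Reagents that add atoms: none
Why: B-alkyl Suzuki–Miyaura coupling of a primary alkylboronic ester with an aryl bromide; the bulky electron-rich biarylphosphine (RuPhos, 2-dicyclohexylphosphino-2',6'-diisopropoxybiphenyl) speeds oxidative addition to the electron-rich bromide and reductive elimination ahead of β-hydride elimination, and the free secondary alcohol is tolerated. No stereocentre is at a reacting carbon, and fluoride then cleaves only the aryl silyl ether to give the one free phenol that step 7 needs.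

Step 7
Reactants: 14 (1R,2S,3R)-1-[4-(benzyloxy)-3,5-dimethoxyphenyl]-4-(4-hydroxy-3,5-dimethoxyphenyl)-2,3-dimethylbutan-1-ol
Product: 16 4-[(2S,3S,4S,5R)-5-[4-(benzyloxy)-3,5-dimethoxyphenyl]-3,4-dimethyloxolan-2-yl]-2,6-dimethoxyphenol, via para-quinone methide 15 (not isolated)
Conditions: undivided cell, graphite anode, Pt cathode, constant current (2 mA cm−2), 2.1 F mol−1, Bu4NBF4 (0.1 M), 2,6-lutidine (2 equiv), MeCN/CH2Cl2 (4:1), 0 °C
Reagents that add atoms: none
Why: At the anode the free phenol of 14, the most easily oxidised site (the benzyloxy-bearing ring and the benzylic alcohol lie at clearly higher potential), loses one electron and its proton to give a phenoxyl radical, and a second electron transfer with loss of the benzylic proton to 2,6-lutidine gives para-quinone methide 15, while protons are reduced to hydrogen at the cathode. The closest known reaction type is the two-electron oxidation of 4-alkyl-2,6-dimethoxyphenols (anodic or with Ag2O) to quinone methides that add alcohols in a 1,6-sense, the ring-closing half of the presumed biosynthesis of these lignans. The ring is closed by 5-exo-trig oxa-1,6-addition of the C5 hydroxyl to the exocyclic carbon, which restores the aromatic ring and forms O1–C2. The new C2 centre is controlled by allylic 1,3-strain in 15: the C3–H bond lies in the plane of the methide facing the ring, the tether reaches C2 from the face away from the C3 methyl, and the aryl group ends up trans to that methyl in a pseudo-equatorial position, which is also the more stable arrangement. The step needs chemoselective oxidation of one of two similar arenes, secured by the benzyl ether on the other phenol, and closure faster than capture of 15 by outside nucleophiles, than its tautomerisation to a styrene and than ipso attack, secured by the non-nucleophilic medium, the weak hindered base and the five-membered transition state. Over-oxidation of 16, itself a phenol, is limited by stopping at about two faradays per mole, and the near-neutral medium leaves the cis C4/C5 pair untouched.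

Step 8
Reactants: 16 4-[(2S,3S,4S,5R)-5-[4-(benzyloxy)-3,5-dimethoxyphenyl]-3,4-dimethyloxolan-2-yl]-2,6-dimethoxyphenol
Product: 17 4,4'-[(2S,3S,4S,5R)-3,4-dimethyloxolane-2,5-diyl]bis(2,6-dimethoxyphenol)
Conditions: H2 (1 atm), Pd/C (10 wt %), EtOAc, rt
Reagents that add atoms: none
Why: Catalytic hydrogenolysis of an aryl benzyl ether, which in neutral ethyl acetate at one atmosphere is much faster than cleavage of the two dialkyl-type benzylic C–O bonds of the ring. No acid is present, the reaction is stopped when 16 is consumed, and none of the four stereocentres is touched.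

## Compound list

1 | syringaldehyde (4-hydroxy-3,5-dimethoxybenzaldehyde) | COc1cc(C=O)cc(OC)c1O | starting material
2 | benzyl bromide | BrCc1ccccc1 | starting material
3 | 4-(benzyloxy)-3,5-dimethoxybenzaldehyde | COc1cc(C=O)cc(OC)c1OCc1ccccc1 | intermediate
4 | (Z)-2-bromobut-2-ene | C/C=C(\Br)C | starting material
5 | 2-(chloromethyl)-4,4,5,5-tetramethyl-1,3,2-dioxaborolane | ClCB1OC(C)(C)C(C)(C)O1 | starting material
6 | (E)-but-2-en-2-yllithium (lithium cis to the C4 methyl, formed in the flask) | C/C=C(\[Li])C | intermediate
7 | 4,4,5,5-tetramethyl-2-[(2Z)-2-methylbut-2-en-1-yl]-1,3,2-dioxaborolane | C/C=C(/C)CB1OC(C)(C)C(C)(C)O1 | intermediate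
8 | 2-{[(1R,2S)-1-[4-(benzyloxy)-3,5-dimethoxyphenyl]-2,3-dimethylbut-3-en-1-yl]oxy}-4,4,5,5-tetramethyl-1,3,2-dioxaborolane (pinacol borate ester, used crude) | CC1(C)OB(O[C@@H](c2cc(OC)c(OCc3ccccc3)c(OC)c2)[C@@H](C)C(C)=C)OC1(C)C | intermediate
9 | 2-{[(1R,2S,3R)-1-[4-(benzyloxy)-3,5-dimethoxyphenyl]-2,3-dimethyl-4-(4,4,5,5-tetramethyl-1,3,2-dioxaborolan-2-yl)butyl]oxy}-4,4,5,5-tetramethyl-1,3,2-dioxaborolane (O,C-diboryl intermediate, formed in the flask) | CC1(C)OB(O[C@@H](c2cc(OC)c(OCc3ccccc3)c(OC)c2)[C@@H](C)[C@H](C)CB2OC(C)(C)C(C)(C)O2)OC1(C)C | intermediate
10 | (1R,2S,3R)-1-[4-(benzyloxy)-3,5-dimethoxyphenyl]-2,3-dimethyl-4-(4,4,5,5-tetramethyl-1,3,2-dioxaborolan-2-yl)butan-1-ol | O[C@@H](c1cc(OC)c(OCc2ccccc2)c(OC)c1)[C@@H](C)[C@H](C)CB1OC(C)(C)C(C)(C)O1 | intermediate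
11 | 4-bromo-2,6-dimethoxyphenol | COc1cc(Br)cc(OC)c1O | starting material
12 | (4-bromo-2,6-dimethoxyphenoxy)(tert-butyl)dimethylsilane | COc1cc(Br)cc(OC)c1O[Si](C)(C)C(C)(C)C | intermediate
13 | (1R,2S,3R)-1-[4-(benzyloxy)-3,5-dimethoxyphenyl]-4-{4-[(tert-butyldimethylsilyl)oxy]-3,5-dimethoxyphenyl}-2,3-dimethylbutan-1-ol (silyl ether of 14, formed in the flask) | O[C@@H](c1cc(OC)c(OCc2ccccc2)c(OC)c1)[C@@H](C)[C@H](C)Cc1cc(OC)c(O[Si](C)(C)C(C)(C)C)c(OC)c1 | intermediate
14 | (1R,2S,3R)-1-[4-(benzyloxy)-3,5-dimethoxyphenyl]-4-(4-hydroxy-3,5-dimethoxyphenyl)-2,3-dimethylbutan-1-ol | O[C@@H](c1cc(OC)c(OCc2ccccc2)c(OC)c1)[C@@H](C)[C@H](C)Cc1cc(OC)c(O)c(OC)c1 | intermediate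
15 | 4-[(2R,3S,4R)-4-[4-(benzyloxy)-3,5-dimethoxyphenyl]-4-hydroxy-2,3-dimethylbutylidene]-2,6-dimethoxycyclohexa-2,5-dien-1-one (para-quinone methide, formed in the flask) | O[C@@H](c1cc(OC)c(OCc2ccccc2)c(OC)c1)[C@@H](C)[C@H](C)C=C1C=C(OC)C(=O)C(OC)=C1 | intermediate
16 | 4-[(2S,3S,4S,5R)-5-[4-(benzyloxy)-3,5-dimethoxyphenyl]-3,4-dimethyloxolan-2-yl]-2,6-dimethoxyphenol | COc1cc([C@H]2O[C@@H](c3cc(OC)c(OCc4ccccc4)c(OC)c3)[C@@H](C)[C@@H]2C)cc(OC)c1O | intermediate
17 | 4,4'-[(2S,3S,4S,5R)-3,4-dimethyloxolane-2,5-diyl]bis(2,6-dimethoxyphenol) | COc1cc([C@H]2O[C@@H](c3cc(OC)c(O)c(OC)c3)[C@@H](C)[C@@H]2C)cc(OC)c1O | target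

## Step count and least certain steps

Total step count: 8 (steps 2 and 5 prepare the two coupling partners). Longest linear sequence: 6 steps (1, 3, 4, 6, 7, 8, counted from 1).

**Step 7 (key step).** What may go wrong: over-oxidation, because 16 is a 4-substituted 2,6-dimethoxyphenol like 14 and is oxidised at nearly the same potential, which would open or cleave the new ring. Other failure processes are capture of the oxidised ring at its ipso carbon by the hydroxyl (six-membered spirodienone) or by traces of water, tautomerisation of 15 to a 4-alkenylphenol (which would erase C3), and coupling of phenoxyl radicals at high current density. A first response within the step is a lower current density, a flow cell, or Ag2O (monovalent silver) in CH2Cl2 as the two-electron oxidant.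

The fallback that changes the approach reaches the same quinone methide 15 without an oxidant, from a benzylic alcohol at the future C2. It sets out from 10 and comes back to the route at 16. Oxidation of the C–B bond of 10 (NaBO3·4H2O, THF/H2O) gives (1R,2S,3S)-1-[4-(benzyloxy)-3,5-dimethoxyphenyl]-2,3-dimethylbutane-1,4-diol F1. TEMPO with PhI(OAc)2 closes it to (3S,4S,5R)-5-[4-(benzyloxy)-3,5-dimethoxyphenyl]-3,4-dimethyloxolan-2-one F2. i-Bu2AlH at −78 °C gives the lactol (3S,4S,5R)-5-[4-(benzyloxy)-3,5-dimethoxyphenyl]-3,4-dimethyloxolan-2-ol F3. The aryllithium made from 12 and n-BuLi adds to the open aldehyde form to give (1R,2S,3S)-1-[4-(benzyloxy)-3,5-dimethoxyphenyl]-4-{4-[(tert-butyldimethylsilyl)oxy]-3,5-dimethoxyphenyl}-2,3-dimethylbutane-1,4-diol F4, as both C4 epimers, which converge. Bu4NF frees the phenol to give (1R,2S,3S)-1-[4-(benzyloxy)-3,5-dimethoxyphenyl]-4-(4-hydroxy-3,5-dimethoxyphenyl)-2,3-dimethylbutane-1,4-diol F5. A catalytic amount of pyridinium p-toluenesulfonate in CH2Cl2 at 0 °C should ionise only the para-hydroxybenzylic alcohol of F5 to 15, which closes as in step 7 to 16.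

**Step 4.** What may go wrong: poor facial selectivity at C3, because the catalyst has to work against the preference of the substrate (attack anti to the large C1 substituent), and slow turnover with a hindered α-branched alkene. Consumption of hydride by acid or unreacted 3 carried over with crude 8 is a further risk. A low ratio would have to be dealt with by separation at 10 or 14, since C3 cannot be epimerised later.

The fallback uses known chemistry without a chiral catalyst at this centre and sets C3 by thermodynamic control in a lactone. It sets out from 8, joins the sequence above at F2 and comes back to the route at 16. 9-BBN and then NaOH/H2O2, which also cleaves the O–B bond of 8, convert 8 into (1R,2S)-1-[4-(benzyloxy)-3,5-dimethoxyphenyl]-2,3-dimethylbutane-1,4-diol F6, as a mixture of C3 epimers. TEMPO with PhI(OAc)2 gives (4S,5R)-5-[4-(benzyloxy)-3,5-dimethoxyphenyl]-3,4-dimethyloxolan-2-one F7, still epimeric at C3. DBU in toluene at 80 °C equilibrates the α-centre to (3S,4S,5R)-5-[4-(benzyloxy)-3,5-dimethoxyphenyl]-3,4-dimethyloxolan-2-one F2, in which the α-methyl is trans to the β-methyl, the all-cis epimer being strongly disfavoured. From F2 the sequence through F3, F4 and F5 described under step 7 is followed. This fallback gives up the anodic closure but keeps the O1–C2 disconnection and intermediate 15.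

**Step 6.** What may go wrong: slow transmetalation of the β-branched primary boronic ester. That leaves time for protodeboronation, for β-hydride elimination after transmetalation, or for early loss of the silyl group, after which the phenoxide slows oxidative addition.

The fallback changes the boron nucleophile to a slow-release trifluoroborate. It sets out from 10 and comes back to the route at 13. KHF2 in MeOH/H2O converts 10 into potassium [(2R,3S,4R)-4-[4-(benzyloxy)-3,5-dimethoxyphenyl]-4-hydroxy-2,3-dimethylbutyl]trifluoroborate F8. F8 is coupled with 12 (Pd(OAc)2, RuPhos, K2CO3, toluene/H2O, 85 °C) to give 13, and fluoride then gives 14 as in step 6.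

## Further compounds

F1 | step 7 | (1R,2S,3S)-1-[4-(benzyloxy)-3,5-dimethoxyphenyl]-2,3-dimethylbutane-1,4-diol | O[C@@H](c1cc(OC)c(OCc2ccccc2)c(OC)c1)[C@@H](C)[C@H](C)CO
F2 | step 7 | (3S,4S,5R)-5-[4-(benzyloxy)-3,5-dimethoxyphenyl]-3,4-dimethyloxolan-2-one | O1[C@@H](c2cc(OC)c(OCc3ccccc3)c(OC)c2)[C@@H](C)[C@H](C)C1=O
F3 | step 7 | (3S,4S,5R)-5-[4-(benzyloxy)-3,5-dimethoxyphenyl]-3,4-dimethyloxolan-2-ol (both C2 epimers) | O1[C@@H](c2cc(OC)c(OCc3ccccc3)c(OC)c2)[C@@H](C)[C@H](C)C1O
F4 | step 7 | (1R,2S,3S)-1-[4-(benzyloxy)-3,5-dimethoxyphenyl]-4-{4-[(tert-butyldimethylsilyl)oxy]-3,5-dimethoxyphenyl}-2,3-dimethylbutane-1,4-diol (both C4 epimers) | O[C@@H](c1cc(OC)c(OCc2ccccc2)c(OC)c1)[C@@H](C)[C@H](C)C(O)c1cc(OC)c(O[Si](C)(C)C(C)(C)C)c(OC)c1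
F5 | step 7 | (1R,2S,3S)-1-[4-(benzyloxy)-3,5-dimethoxyphenyl]-4-(4-hydroxy-3,5-dimethoxyphenyl)-2,3-dimethylbutane-1,4-diol (both C4 epimers) | O[C@@H](c1cc(OC)c(OCc2ccccc2)c(OC)c1)[C@@H](C)[C@H](C)C(O)c1cc(OC)c(O)c(OC)c1
F6 | step 4 | (1R,2S)-1-[4-(benzyloxy)-3,5-dimethoxyphenyl]-2,3-dimethylbutane-1,4-diol (both C3 epimers) | O[C@@H](c1cc(OC)c(OCc2ccccc2)c(OC)c1)[C@@H](C)C(C)CO
F7 | step 4 | (4S,5R)-5-[4-(benzyloxy)-3,5-dimethoxyphenyl]-3,4-dimethyloxolan-2-one (both C3 epimers) | O1[C@@H](c2cc(OC)c(OCc3ccccc3)c(OC)c2)[C@@H](C)C(C)C1=O
F8 | step 6 | potassium [(2R,3S,4R)-4-[4-(benzyloxy)-3,5-dimethoxyphenyl]-4-hydroxy-2,3-dimethylbutyl]trifluoroborate | [K+].O[C@@H](c1cc(OC)c(OCc2ccccc2)c(OC)c1)[C@@H](C)[C@H](C)C[B-](F)(F)F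
A1 | alternative 1 | (3S,4S,5S)-5-[4-(benzyloxy)-3,5-dimethoxyphenyl]-3,4-dimethyloxolan-2-one | COc1cc([C@H]2OC(=O)[C@@H](C)[C@@H]2C)cc(OC)c1OCc1ccccc1
A2 | alternative 1 | (5S)-5-[4-(benzyloxy)-3,5-dimethoxyphenyl]furan-2(5H)-one | COc1cc([C@H]2OC(=O)C=C2)cc(OC)c1OCc1ccccc1
A3 | alternative 1 | (2S,3S,4S,5R)-2,5-bis[4-(benzyloxy)-3,5-dimethoxyphenyl]-3,4-dimethyloxolane | COc1cc([C@H]2O[C@@H](c3cc(OC)c(OCc4ccccc4)c(OC)c3)[C@@H](C)[C@@H]2C)cc(OC)c1OCc1ccccc1
A4 | alternative 2 | methyl (2S,3S)-2,5-bis[4-(benzyloxy)-3,5-dimethoxyphenyl]-3-methyl-2,3-dihydrofuran-4-carboxylate | COc1cc([C@H]2OC(c3cc(OC)c(OCc4ccccc4)c(OC)c3)=C(C(=O)OC)[C@@H]2C)cc(OC)c1OCc1ccccc1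
A5 | alternative 2 | methyl 3-[4-(benzyloxy)-3,5-dimethoxyphenyl]-2-diazo-3-oxopropanoate | COC(=O)C(=[N+]=[N-])C(=O)c1cc(OC)c(OCc2ccccc2)c(OC)c1
A6 | alternative 2 | 2-(benzyloxy)-1,3-dimethoxy-5-[(1E)-prop-1-en-1-yl]benzene | C/C=C/c1cc(OC)c(OCc2ccccc2)c(OC)c1
A7 | alternative 3 | [4-(benzyloxy)-3,5-dimethoxyphenyl]boronic acid | OB(O)c1cc(OC)c(OCc2ccccc2)c(OC)c1
A8 | alternative 3 | (1R,2S)-1-[4-(benzyloxy)-3,5-dimethoxyphenyl]-2,3-dimethylbut-3-en-1-ol | O[C@@H](c1cc(OC)c(OCc2ccccc2)c(OC)c1)[C@@H](C)C(C)=C
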